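**Remarks on the chemistry.** The isocoumarin is numbered C1 (lactone carbonyl), O2, C3, C4, C4a, C5–C8, C8a. Ring A is the benzene ring C4a–C8a. Ring B is the phenoxy ring, with primed atoms C1'–C6' and the ether oxygen on C1'. The target has no stereocentre. Olivetol (5-pentylbenzene-1,3-diol) is assumed to be commercially available; it is used for ring B because it fixes the position of the benzyl ether without a selective monoalkylation of a catechol.

## Analysis of the target

The target is a 1H-isochromen-1-one: benzene ring A (C4a, C5, C6, C7, C8, C8a) fused to an α-pyranone ring (C1, O2, C3, C4), with a pentyl chain on C3, a free hydroxyl on C6 and an aryloxy group on C8. Ring B is a benzene ring whose ether carbon C1' lies between a hydroxyl (C2') and a pentyl chain (C6'), with a methoxy group on C4'. There is no stereocentre and no double bond of defined geometry, so the problem is purely one of regiochemistry. The sensitive groups are the enol lactone (opened by hydroxide, and its C3=C4 bond can be hydrogenated), the two free phenols, and the single methyl ether on C4', which must survive whatever unmasks the phenols on C6 and C2'. The hard part is the diaryl ether: its oxygen has two ortho substituents on ring B and sits on C8, next to the carbon that carries the lactone carbonyl, so three of the four ortho positions around the ether are occupied. Ring A also carries substituents on the contiguous carbons C8, C8a and C4a. The plan rests on one feature: C8 bears an atom that can arrive as a nucleophile (the phenoxide oxygen of ring B) and its neighbour C8a bears a carbon that can arrive as an electrophile (C1, as carbon dioxide). This vicinal pairing is what addition across an aryne delivers, and a halogen on C4a, beside the aryne bond, can both steer that addition and later become the C4a–C4 bond.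

## Retrosynthetic reasoning

**Target 22 to dibenzyl ether 21.** The phenols on C6 and C2' are masked as benzyl ethers. Benzyl is chosen because it survives organolithium, fluoride, palladium and hydroxide, and because a boron Lewis acid at low temperature removes it without touching the C4' methyl ether or reducing the C3=C4 bond. One final operation frees both phenols.

**Isocoumarin 21 to alkynyl acid 20.** The O2–C3 bond is cut. In the forward direction the carboxyl oxygen adds 6-endo to an alkyne whose distal carbon already carries the pentyl chain. This makes the pyranone ring at the correct oxidation level in an atom-neutral isomerisation, with no need to functionalise C4 separately.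

**Acid 20 to ester 19, then to bromo ester 17 and hept-1-yne 18.** The C4a–C4 bond is cut as an aryl–alkynyl bond. A bromine on C4a is the natural partner for a cross-coupling with 18, which brings in C4, C3 and the pentyl chain in one piece. The carboxyl travels through the coupling as its methyl ester 17, made from acid 16 by carboxylate alkylation, and is freed again afterwards.

**Bromo acid 16 to silyl triflate 6, phenol 12 and carbon dioxide 13.** This is the central disconnection: O–C8 and C8a–C1 are cut together. A copper- or palladium-mediated etherification, or an ipso-substitution, would have to bring a doubly ortho-flanked phenoxide onto a carbon next to a carboxyl group. Addition of phenoxide 14 to the strained triple bond of aryne 15 has an early, undemanding transition state and needs no metal insertion. The addition leaves a carbanion on exactly the carbon that needs C1, and 13 can supply that carbon. The bromine beside the aryne bond decides which aryne carbon is attacked and is kept as the handle for C4. The forward reaction must put the oxygen on the carbon remote from bromine and must carboxylate the aryl anion before it is protonated or expels bromide.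

**Silyl triflate 6 to 4-(benzyloxy)phenol 1.** The ortho-silyl aryl triflate comes from a 2,6-dibromophenol by the standard sequence: silyl ether 3, then bromine–lithium exchange with migration of silicon from oxygen to carbon (via 4 and 5), then triflation. Using two equivalent bromines means one is consumed to place silicon and the other remains exactly where C4a needs it. Dibromophenol 2 comes from ortho-dibromination of 1.

**Phenol 12 to olivetol 7.** The free hydroxyl of 12 is traced back to a formyl group (aldehyde 10, by aryl-migrating peracid oxidation via formate 11). The benzyl ether is installed while the formyl group is still present, so the hydroxyl ends up between pentyl and benzyloxy by construction. Aldehyde 10 comes from 7 by formylation next to the pentyl chain (8), methylation of the non-chelated hydroxyl (9) and benzylation of the chelated one.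

## Alternatives that were turned down

**Alternative 1: ring B built by annulation on the ether oxygen.**
- Disconnection: ring B is cut at C1'–C6' and C2'–C3'. This leads back to an aryloxymalonate already attached to ring A, dimethyl 2-[5-(benzyloxy)-2-(methoxycarbonyl)-3-methylphenoxy]propanedioate (A1), and the enone (E)-non-3-en-2-one (A2).
- Forward key step: under NaOMe the malonate carbanion of A1 adds to the β-carbon of A2. The methyl ketone enolate then condenses onto one malonate ester and closes a cyclohexane-1,3-dione, methyl 4-(benzyloxy)-2-{[1-(methoxycarbonyl)-2,4-dioxo-6-pentylcyclohexyl]oxy}-6-methylbenzoate (A3), as a mixture of stereoisomers.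
- For: the crowded ether is never made by arylation. The O–C1' bond comes from plain alkylation of a ring A phenol, and Michael–Claisen annulation is established chemistry. On the reliability of the key step this alternative is stronger than the chosen route.
- Against: A3 is far from ring B. The extra ester must be removed, the dione dehydrogenated to the aromatic level, and the two oxygens on C2' and C4' differentiated so that only C4' is methylated. Two stereocentres are made only to be destroyed. Ring A of A3 carries a methyl group on C4a, so C4, C3 and the pentyl chain must still be added by lateral metalation and acylation of an ortho-toluate in the presence of the half-finished ring B.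
- Comparison: the chosen route brings ring B in complete and sets the ether and C1 in one operation. It accepts an unproven key step in exchange for a much shorter sequence after it.

**Alternative 2: ring A by cyclobutenone benzannulation.**
- Disconnection: the ring A bonds C6–C7 and C8–C8a are cut. This leads back to 3-methylcyclobut-2-en-1-one (A4) and the ethynyl ether of the ring B phenol, 1-(benzyloxy)-2-(ethynyloxy)-5-methoxy-3-pentylbenzene (A5).
- Forward key step: on heating, A4 opens to a vinylketene and adds to A5. The resulting vinylcyclobutenone opens and undergoes six-electron ring closure, giving 3-[2-(benzyloxy)-4-methoxy-6-pentylphenoxy]-5-methylphenol (A6).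
- For: the cascade is pericyclic, metal-free and regiochemically reliable, and the hindered oxygen is attached to a small two-carbon unit rather than to a substituted arene. On predictability of regiochemistry it is at least equal to the chosen route.
- Against: A6 has hydrogen on C8a and a methyl group on C4a. C1 must then be introduced at the most hindered ring position, between the aryloxy and methyl groups, in competition with two open positions activated by the free hydroxyl and with the electron-rich ring B. The methyl group must afterwards be elaborated into C4, C3 and the pentyl chain. A4 is volatile and takes several steps to make, and A5 must be made from the doubly ortho-substituted phenol 12.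
- Comparison: the chosen aryne route places C1 on C8a as part of the ether-forming event and leaves a bromine on C4a, so no later C–H functionalisation of ring A is needed.

**Alternative 3: ring A from a fused pyranone by cycloaddition and loss of carbon dioxide.**
- Disconnection: C6–C7 and C5–C4a are cut. This leads back to 4-[2-(benzyloxy)-4-methoxy-6-pentylphenoxy]-7-pentyl-2H,5H-pyrano[4,3-b]pyran-2,5-dione (A7) and (triisopropylsilyloxy)ethyne (A8).
- Forward key step: Diels–Alder addition of A8 across the aryloxy-bearing pyranone ring of A7, then extrusion of carbon dioxide from the bridged adduct. This gives 8-[2-(benzyloxy)-4-methoxy-6-pentylphenoxy]-3-pentyl-6-(triisopropylsilyloxy)-1H-isochromen-1-one (A9).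
- For: this is the most convergent plan. A9 is the complete skeleton with every substituent in place, and only two deprotections remain. The polarity of the ynol ether matches the required orientation. In endgame step economy it is stronger than the chosen route.
- Against: A7 is itself a multistep target. The bicyclic dione must be assembled, its C4 oxygen activated and then displaced by the hindered phenoxide of 12. A7 contains two pyranone rings that can both act as dienes or as Michael acceptors. A8 is thermally labile at the temperatures such electron-poor pyranones usually need. The uncertain step therefore comes late, on the most valuable intermediate.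
- Comparison: the chosen route also has one uncertain step, but it is reached from two simple arenes in three and four steps, and the later steps are ordinary and cheap to repeat.

Key step: step 8

## Route

Step 1
Reactants: 1 4-(benzyloxy)phenol
Product: 2 4-(benzyloxy)-2,6-dibromophenol
Conditions: NBS (2.1 equiv), i-Pr2NH (cat.), CH2Cl2, 0 °C → rt
Reagents that add atoms: N-bromosuccinimide, O=C1CCC(=O)N1Br
Why: Electrophilic aromatic bromination; the free hydroxyl is the strongest donor, the amine-mediated NBS protocol delivers bromine ortho to a phenol, and the para position is blocked by the benzyloxy group, so both bromines should enter at C2 and C6.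

Step 2
Reactants: 2 4-(benzyloxy)-2,6-dibromophenol
Product: 3 [4-(benzyloxy)-2,6-dibromophenoxy]trimethylsilane
Conditions: (Me3Si)2NH, THF, reflux; evaporate to dryness
Reagents that add atoms: hexamethyldisilazane, C[Si](C)(C)N[Si](C)(C)C
Why: O-silylation of a phenol by hexamethyldisilazane with loss of ammonia; the crude silyl ether is dried and used directly.

Step 3
Reactants: 3 [4-(benzyloxy)-2,6-dibromophenoxy]trimethylsilane
Product: 6 4-(benzyloxy)-2-bromo-6-(trimethylsilyl)phenyl trifluoromethanesulfonate, via aryllithium 4 (not isolated), via lithium silylphenoxide 5 (not isolated)
Conditions: n-BuLi (1.05 equiv), THF, −100 → −80 °C; then Tf2O, −100 °C → rt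
Reagents that add atoms: trifluoromethanesulfonic anhydride, O=S(=O)(OS(=O)(=O)C(F)(F)F)C(F)(F)F
Why: Bromine–lithium exchange at one of the two equivalent bromides gives 4, whose carbanion is ortho to the silyloxy group and meta to the remaining bromine, so it cannot eliminate to an aryne and instead undergoes the anionic 1,3-shift of silicon from oxygen to carbon (retro-Brook rearrangement) to give 5. O-Triflation of 5 then gives the ortho-silyl aryl triflate.

Step 4
Reactants: 7 olivetol (5-pentylbenzene-1,3-diol)
Product: 8 2,4-dihydroxy-6-pentylbenzaldehyde
Conditions: POCl3, DMF, 0 °C → rt; then H2O, 50 °C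
Reagents that add atoms: N,N-dimethylformamide, CN(C)C=O; water, O
Why: Vilsmeier–Haack formylation; the chloroiminium ion should attack the resorcinol position ortho to one hydroxyl and para to the other (next to the pentyl chain) rather than the more crowded position between the two hydroxyls, and hydrolysis of the iminium salt gives the aldehyde.

Step 5
Reactants: 8 2,4-dihydroxy-6-pentylbenzaldehyde
Product: 9 2-hydroxy-4-methoxy-6-pentylbenzaldehyde
Conditions: MeI (1.05 equiv), K2CO3, acetone, rt → 45 °C
Reagents that add atoms: iodomethane, CI
Why: Williamson ether synthesis; the C2 hydroxyl is held in a hydrogen bond to the formyl oxygen and is less nucleophilic than the C4 hydroxyl, so one equivalent of iodomethane should alkylate C4–OH only.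

Step 6
Reactants: 9 2-hydroxy-4-methoxy-6-pentylbenzaldehyde
Product: 10 2-(benzyloxy)-4-methoxy-6-pentylbenzaldehyde
Conditions: BnBr, K2CO3, DMF, 60 °C
Reagents that add atoms: benzyl bromide, BrCc1ccccc1
Why: Williamson benzylation of the remaining, chelated phenol under slightly more forcing conditions; only one hydroxyl is left, so no selectivity is required.

Step 7
Reactants: 10 2-(benzyloxy)-4-methoxy-6-pentylbenzaldehyde
Product: 12 2-(benzyloxy)-4-methoxy-6-pentylphenol, via aryl formate 11 (not isolated)
Conditions: mCPBA, CH2Cl2, 0 °C → rt; then K2CO3 (cat.), MeOH, rt
Reagents that add atoms: 3-chloroperoxybenzoic acid, OOC(=O)c1cccc(Cl)c1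
Why: Baeyer–Villiger (Dakin-type) oxidation; the electron-rich aryl group migrates in preference to hydride and gives formate 11, which is methanolysed to the phenol. Because the formyl carbon is exchanged for oxygen after the benzyl ether is in place, the free hydroxyl must lie between the pentyl and benzyloxy groups.

Step 8
Reactants: 6 4-(benzyloxy)-2-bromo-6-(trimethylsilyl)phenyl trifluoromethanesulfonate; 12 2-(benzyloxy)-4-methoxy-6-pentylphenol; 13 carbon dioxide
Product: 16 4-(benzyloxy)-2-[2-(benzyloxy)-4-methoxy-6-pentylphenoxy]-6-bromobenzoic acid, via potassium phenoxide 14 (not isolated), via bromoaryne 15 (not isolated)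
Conditions: 12 (1.3 equiv), KH (1.25 equiv), THF, 0 °C; 18-crown-6, CO2 (1 atm); then 6 (slow addition), CsF, 0 °C → rt; 1 M HCl
Reagents that add atoms: none
Why: Proposed new method: fluoride attacks silicon of 6 and triflate leaves, giving aryne 15. Phenoxide 14 has both ortho positions and the para position occupied and can therefore react only through oxygen; it should add to the aryne carbon remote from bromine (the future C8), because the C–Br bond distorts the aryne so that this carbon is the more electrophilic one and the developing carbanion on the future C8a sits beside the inductively withdrawing halogen. The benzyloxy group para to that carbanion opposes this only weakly. The aryl anion is generated with a preformed potassium salt in an aprotic medium that contains no O–H or N–H donor, so it should be captured by 13, present in large excess in the saturated solution, forming C8a–C1 as the carboxylate; acid work-up gives 16. The closest known reaction types are the fluoride-mediated O-arylation of phenols with ortho-silyl aryl triflates and the three-component union of arynes, amines and carbon dioxide to anthranilic acids; a phenoxide as the nucleophile in this carboxylative coupling has not been shown. No ring closes and no stereocentre forms. The step needs regioselective addition to the unsymmetrical aryne, which the bromine beside the triple bond secures, and carboxylation faster than protonation or bromide loss from the ortho-bromoaryl anion, which the absence of proton donors, the low stationary aryne concentration and the excess of 13 are meant to secure. Reversible carbonate formation between 14 and 13 lowers the concentration of free phenoxide but is disfavoured by the two ortho substituents and does not consume it.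

Step 9
Reactants: 16 4-(benzyloxy)-2-[2-(benzyloxy)-4-methoxy-6-pentylphenoxy]-6-bromobenzoic acid
Product: 17 methyl 4-(benzyloxy)-2-[2-(benzyloxy)-4-methoxy-6-pentylphenoxy]-6-bromobenzoate
Conditions: MeI, K2CO3, DMF, rt
Reagents that add atoms: iodomethane, CI
Why: O-alkylation of the carboxylate (SN2 at iodomethane), which, unlike acid-catalysed esterification, needs no attack at the doubly ortho-flanked carbonyl carbon; the ester keeps the carboxyl out of the copper and palladium chemistry of the next step.

Step 10
Reactants: 17 methyl 4-(benzyloxy)-2-[2-(benzyloxy)-4-methoxy-6-pentylphenoxy]-6-bromobenzoate; 18 hept-1-yne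
Product: 19 methyl 4-(benzyloxy)-2-[2-(benzyloxy)-4-methoxy-6-pentylphenoxy]-6-(hept-1-yn-1-yl)benzoate
Conditions: PdCl2(PPh3)2 (5 mol%), CuI (10 mol%), Et3N, DMF, 70 °C
Reagents that add atoms: none
Why: Sonogashira coupling forming C4a–C4; the bromide is ortho to the ester, which favours oxidative addition to zerovalent palladium, it has one free ortho position, and it is the only carbon–halogen bond in the molecule.

Step 11
Reactants: 19 methyl 4-(benzyloxy)-2-[2-(benzyloxy)-4-methoxy-6-pentylphenoxy]-6-(hept-1-yn-1-yl)benzoate
Product: 20 4-(benzyloxy)-2-[2-(benzyloxy)-4-methoxy-6-pentylphenoxy]-6-(hept-1-yn-1-yl)benzoic acid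
Conditions: LiOH·H2O, THF/MeOH/H2O, 60 °C; then 1 M HCl
Reagents that add atoms: lithium hydroxide, [Li+].[OH-]
Why: Saponification by acyl–oxygen cleavage; one ortho group is a linear alkynyl group and the other an oxygen-linked aryl, so the carbonyl should remain accessible to hydroxide on warming. The diaryl ether, the benzyl ethers and the unactivated alkyne are inert to aqueous base.

Step 12
Reactants: 20 4-(benzyloxy)-2-[2-(benzyloxy)-4-methoxy-6-pentylphenoxy]-6-(hept-1-yn-1-yl)benzoic acid
Product: 21 6-(benzyloxy)-8-[2-(benzyloxy)-4-methoxy-6-pentylphenoxy]-3-pentyl-1H-isochromen-1-one
Conditions: AgOSO2CF3 (AgOTf, 10 mol%), CH2Cl2, rt, dark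
Reagents that add atoms: none
Why: Silver-catalysed cycloisomerisation of a 2-alkynylbenzoic acid; π-activation places positive character on the pentyl-bearing alkyne carbon, because the other alkyne carbon is attached to an arene with an ortho carboxyl and only meta oxygen donors. The carboxyl oxygen should therefore close 6-endo-dig, forming O2–C3, and protodemetalation gives the isocoumarin.

Step 13
Reactants: 21 6-(benzyloxy)-8-[2-(benzyloxy)-4-methoxy-6-pentylphenoxy]-3-pentyl-1H-isochromen-1-one
Product: 22 6-hydroxy-8-(2-hydroxy-4-methoxy-6-pentylphenoxy)-3-pentyl-1H-isochromen-1-one (CNP0409817.0)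
Conditions: BCl3 (5 equiv), C6HMe5 (6 equiv), CH2Cl2, −78 °C; MeOH quench
Reagents that add atoms: none
Why: Lewis-acid cleavage of aryl benzyl ethers with pentamethylbenzene as a non-basic scavenger for the benzyl cation; at −78 °C BCl3 should remove both benzyl groups and leave the unchelated C4' methyl ether, the diaryl ether and the lactone intact. It also avoids hydrogenation conditions that could reduce the C3=C4 bond.

## Compound list

1 | 4-(benzyloxy)phenol | Oc1ccc(OCc2ccccc2)cc1 | starting material
2 | 4-(benzyloxy)-2,6-dibromophenol | Oc1c(Br)cc(OCc2ccccc2)cc1Br | intermediate
3 | [4-(benzyloxy)-2,6-dibromophenoxy]trimethylsilane | C[Si](C)(C)Oc1c(Br)cc(OCc2ccccc2)cc1Br | intermediate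
4 | [5-(benzyloxy)-3-bromo-2-(trimethylsilyloxy)phenyl]lithium | [Li]c1cc(OCc2ccccc2)cc(Br)c1O[Si](C)(C)C | intermediate
5 | lithium 4-(benzyloxy)-2-bromo-6-(trimethylsilyl)phenoxide | [Li+].[O-]c1c(Br)cc(OCc2ccccc2)cc1[Si](C)(C)C | intermediate
6 | 4-(benzyloxy)-2-bromo-6-(trimethylsilyl)phenyl trifluoromethanesulfonate | C[Si](C)(C)c1cc(OCc2ccccc2)cc(Br)c1OS(=O)(=O)C(F)(F)F | intermediate
7 | olivetol (5-pentylbenzene-1,3-diol) | CCCCCc1cc(O)cc(O)c1 | starting material
8 | 2,4-dihydroxy-6-pentylbenzaldehyde | CCCCCc1cc(O)cc(O)c1C=O | intermediate
9 | 2-hydroxy-4-methoxy-6-pentylbenzaldehyde | CCCCCc1cc(OC)cc(O)c1C=O | intermediate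
10 | 2-(benzyloxy)-4-methoxy-6-pentylbenzaldehyde | CCCCCc1cc(OC)cc(OCc2ccccc2)c1C=O | intermediate
11 | 2-(benzyloxy)-4-methoxy-6-pentylphenyl formate | CCCCCc1cc(OC)cc(OCc2ccccc2)c1OC=O | intermediate
12 | 2-(benzyloxy)-4-methoxy-6-pentylphenol | CCCCCc1cc(OC)cc(OCc2ccccc2)c1O | intermediate
13 | carbon dioxide | O=C=O | starting material
14 | potassium 2-(benzyloxy)-4-methoxy-6-pentylphenoxide | [K+].CCCCCc1cc(OC)cc(OCc2ccccc2)c1[O-] | intermediate
15 | 5-(benzyloxy)-3-bromobenzyne (1-(benzyloxy)-3-bromo-4,5-didehydrobenzene) | BrC1=CC(OCc2ccccc2)=CC#C1 | intermediate
16 | 4-(benzyloxy)-2-[2-(benzyloxy)-4-methoxy-6-pentylphenoxy]-6-bromobenzoic acid | O=C(O)c1c(Br)cc(OCc2ccccc2)cc1Oc1c(OCc2ccccc2)cc(OC)cc1CCCCC | intermediate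
17 | methyl 4-(benzyloxy)-2-[2-(benzyloxy)-4-methoxy-6-pentylphenoxy]-6-bromobenzoate | COC(=O)c1c(Br)cc(OCc2ccccc2)cc1Oc1c(OCc2ccccc2)cc(OC)cc1CCCCC | intermediate
18 | hept-1-yne | C#CCCCCC | starting material
19 | methyl 4-(benzyloxy)-2-[2-(benzyloxy)-4-methoxy-6-pentylphenoxy]-6-(hept-1-yn-1-yl)benzoate | COC(=O)c1c(C#CCCCCC)cc(OCc2ccccc2)cc1Oc1c(OCc2ccccc2)cc(OC)cc1CCCCC | intermediate
20 | 4-(benzyloxy)-2-[2-(benzyloxy)-4-methoxy-6-pentylphenoxy]-6-(hept-1-yn-1-yl)benzoic acid | O=C(O)c1c(C#CCCCCC)cc(OCc2ccccc2)cc1Oc1c(OCc2ccccc2)cc(OC)cc1CCCCC | intermediate
21 | 6-(benzyloxy)-8-[2-(benzyloxy)-4-methoxy-6-pentylphenoxy]-3-pentyl-1H-isochromen-1-one | CCCCCc1cc2cc(OCc3ccccc3)cc(Oc3c(OCc4ccccc4)cc(OC)cc3CCCCC)c2c(=O)o1 | intermediate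
22 | 6-hydroxy-8-(2-hydroxy-4-methoxy-6-pentylphenoxy)-3-pentyl-1H-isochromen-1-one | CCCCCc1cc2cc(O)cc(Oc3c(O)cc(OC)cc3CCCCC)c2c(=O)o1 | target

## Totals and risks

Total: 13 steps. Longest linear sequence: 10 steps (steps 4–13, from olivetol 7). The ring A branch (steps 1–3) joins at step 8.

The least certain steps are, in order of risk, step 8 (the key step), step 12, step 11 and step 13.

The key step, step 8, is the least certain. Three processes could divert it: proton capture by the aryl anion from adventitious donors, giving O-arylation without carboxylation; loss of bromide from the ortho-bromoaryl anion, which opens a second aryne and leads to further additions; and sequestration of the phenoxide as its carbonate, which would let fluoride or the product carboxylate add to the aryne instead. Addition with reversed regiochemistry is the least likely of the failure modes. The fallback for step 8 abandons the aryne and makes the O–C8 bond by nucleophilic aromatic substitution, with C1 already present as an aldehyde. It sets out from phenol 12 and returns to the route at acid 16. Commercial 3-bromo-5-fluorophenol (Oc1cc(F)cc(Br)c1) is benzylated (BnBr, K2CO3, DMF) to 1-(benzyloxy)-3-bromo-5-fluorobenzene F1. LiN(i-Pr)2 at −78 °C removes the proton of F1 that is flanked by fluorine and bromine, and DMF then gives 4-(benzyloxy)-2-bromo-6-fluorobenzaldehyde F2. Phenol 12 displaces the fluoride of F2, which lies ortho to the formyl group (Cs2CO3, DMF, 100–120 °C), to give 4-(benzyloxy)-2-[2-(benzyloxy)-4-methoxy-6-pentylphenoxy]-6-bromobenzaldehyde F3. Pinnick oxidation of F3 (NaClO2, NaH2PO4, 2-methylbut-2-ene, t-BuOH/H2O) then gives 16.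

Next in risk is step 12. The carboxyl may close through the other alkyne carbon (5-exo), because silver catalysis of free alkynyl acids does not always discriminate sharply between the two modes; this would give an alkylidene phthalide in place of the isocoumarin. The fallback for step 12 builds the pyranone without an alkyne. It sets out from bromo acid 16 and returns at 21, replacing steps 9–12. Tridecane-6,8-dione F4, made by Claisen condensation of heptan-2-one (CCCCCC(C)=O) with ethyl hexanoate (CCCCCC(=O)OCC) using NaH, is coupled with 16 under copper catalysis (CuI, K3PO4, DMF, 100 °C). C-Arylation of F4, loss of one hexanoyl group by retro-Claisen cleavage and cyclodehydration of the resulting aryl ketone give 21, with the ketone carbon necessarily becoming C3.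

Then comes step 11. Hydrolysis of the 2,6-disubstituted benzoate may be slow, and forcing it risks base-induced 5-exo closure of the carboxylate onto the alkyne or hydration of the alkyne. The fallback for step 11 skips the free acid. It sets out from ester 19 and returns at 21; no new compound arises (F0). Ester 19 is treated with a carbophilic Lewis acid and a Brønsted acid (Cu(OSO2CF3)2 cat., CF3CO2H, 1,2-dichloroethane, 60 °C). The ester carbonyl oxygen closes 6-endo on the activated alkyne and the methyl group is lost from the oxocarbenium ion. Partial loss of benzyl groups under these conditions would be harmless, since they are removed in the next step.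

Last is step 13. The C4' methyl ether may be cleaved on over-exposure, and the electron-rich ring B may be C-benzylated if the scavenger does not intercept the benzyl cation. The fallback for step 13 changes from Lewis-acid to reductive cleavage. It sets out from 21 and ends at 22; no new compound arises (F0). Hydrogenolysis (H2, 1 atm, Pd/C, EtOAc, rt) removes both benzyl groups as toluene and cannot touch the methyl ether; it is stopped at full debenzylation to avoid slow reduction of the C3=C4 bond.

## Further compounds

F1 | step 8 | 1-(benzyloxy)-3-bromo-5-fluorobenzene | Fc1cc(Br)cc(OCc2ccccc2)c1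
F2 | step 8 | 4-(benzyloxy)-2-bromo-6-fluorobenzaldehyde | O=Cc1c(F)cc(OCc2ccccc2)cc1Br
F3 | step 8 | 4-(benzyloxy)-2-[2-(benzyloxy)-4-methoxy-6-pentylphenoxy]-6-bromobenzaldehyde | O=Cc1c(Br)cc(OCc2ccccc2)cc1Oc1c(OCc2ccccc2)cc(OC)cc1CCCCC
F4 | step 12 | tridecane-6,8-dione | CCCCCC(=O)CC(=O)CCCCC
F0 | step 11 | none | none
F0 | step 13 | none | none
A1 | alternative 1 | dimethyl 2-[5-(benzyloxy)-2-(methoxycarbonyl)-3-methylphenoxy]propanedioate | COC(=O)C(Oc1cc(OCc2ccccc2)cc(C)c1C(=O)OC)C(=O)OC
A2 | alternative 1 | (E)-non-3-en-2-one | CCCCC/C=C/C(C)=O
A3 | alternative 1 | methyl 4-(benzyloxy)-2-{[1-(methoxycarbonyl)-2,4-dioxo-6-pentylcyclohexyl]oxy}-6-methylbenzoate (mixture of stereoisomers) | COC(=O)c1c(C)cc(OCc2ccccc2)cc1OC1(C(=O)OC)C(CCCCC)CC(=O)CC1=O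
A4 | alternative 2 | 3-methylcyclobut-2-en-1-one | CC1=CC(=O)C1
A5 | alternative 2 | 1-(benzyloxy)-2-(ethynyloxy)-5-methoxy-3-pentylbenzene | C#COc1c(OCc2ccccc2)cc(OC)cc1CCCCC
A6 | alternative 2 | 3-[2-(benzyloxy)-4-methoxy-6-pentylphenoxy]-5-methylphenol | Cc1cc(O)cc(Oc2c(OCc3ccccc3)cc(OC)cc2CCCCC)c1
A7 | alternative 3 | 4-[2-(benzyloxy)-4-methoxy-6-pentylphenoxy]-7-pentyl-2H,5H-pyrano[4,3-b]pyran-2,5-dione | CCCCCC1=CC2=C(C(=O)O1)C(Oc1c(OCc3ccccc3)cc(OC)cc1CCCCC)=CC(=O)O2
A8 | alternative 3 | (triisopropylsilyloxy)ethyne | C#CO[Si](C(C)C)(C(C)C)C(C)C
A9 | alternative 3 | 8-[2-(benzyloxy)-4-methoxy-6-pentylphenoxy]-3-pentyl-6-(triisopropylsilyloxy)-1H-isochromen-1-one | CCCCCc1cc2cc(O[Si](C(C)C)(C(C)C)C(C)C)cc(Oc3c(OCc4ccccc4)cc(OC)cc3CCCCC)c2c(=O)o1
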